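## Structural features

Palstatin is a flavonolignan. It is a 5,7-dihydroxyflavone (ring A fused to the pyranone ring C) whose ring B is oxygenated at C3', C4' and C5'; O5' is a methyl ether, and O3' and O4' are bridged by two carbons into a 2,3-dihydro-1,4-benzodioxine ring. Ca, the dioxane carbon on O3', carries a 4-hydroxy-3,5-dimethoxyphenyl group, and Cb, the dioxane carbon on O4', carries CH2OH. These two adjacent carbons are the only stereocentres, both R, with the substituents trans. The fragile bond is the benzylic aryl ether Ca–O3': with the para phenol free it can open to a quinone methide under base, it can ionise under strong Lewis acid, and it is a benzyl-type ether under hydrogenolysis. The free phenols and the C2=C3 enone add sensitivity to oxidation and reduction. The flavone is routine, so the real difficulty lies in the dioxane: O3' must go to Ca and O4' to Cb, and absolute and relative configuration must both be fixed. The key step uses the fact that Cb is bonded both to O4' and to the CH2OH carbon, so Cb and that CH2 can be the two carbons of a terminal oxirane. A phenoxide at C4', tethered through C4'–C3'–O3'–Ca, can open this oxirane at Cb; this closes the dioxane, frees the hydroxymethyl group and converts (S)-Cb into the (R)-Cb of the trans ring.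

## Logic of the disconnections

20 ⇒ 19. The three phenolic O–H bonds (O5, O7 and the para oxygen of the pendant aryl ring) are replaced by O–benzyl bonds. The para-hydroxyaryl group is what makes Ca labile to base, so it is unmasked last. All earlier intermediates are then non-phenolic and one neutral operation ends the synthesis. The forward step must cleave three aryl benzyl ethers without touching Ca–O3' or C2=C3.

19 ⇒ 17 (through 18). The O1–C2 bond of ring C is cut by formal addition of water, and the primary alcohol is returned to its silyl ether. A flavone is the cyclodehydration product of an ortho-hydroxyaryl 1,3-diketone, and the acid that closes the ring also removes the silyl group. One step is saved, but the forward step is limited to a Brønsted acid that does not ionise Ca–O3'.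

17 ⇒ 16 ⇒ 13 + 15. The C2–C3 bond is cut by moving the ring B acyl group from carbon back to the phenolic oxygen of ring A, and then the ester C–O bond is cut. This makes the C–C bond intramolecular and divides the molecule into an achiral ring A ketone and a chiral ring B acid. The forward steps need a single free phenol in 15, a single carboxyl group in 13 and an enolisation that spares the silyl ether.

15 ⇒ 14. Two O–benzyl bonds are cut. The third hydroxyl stays free because it is hydrogen-bonded to the ketone, so only the stoichiometry of the halide needs control.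

13 ⇒ 12 ⇒ 11. The acid is returned to the methyl ester and the O–Si bond is cut. The primary alcohol would otherwise compete in the esterification of step 11, so it is capped before the ester is hydrolysed.

11 ⇒ 10 ⇒ 9. This is the strategic cut, Cb–O4'. It removes the ring and one stereocentre and leaves an acyclic ether whose Cb is the carbon of an oxirane. The forward step must give 6-exo attack by O4' at Cb with inversion, and must not allow 7-endo attack at CH2. A free phenol next to an oxirane should not be stored, so 10 is released from its allyl ether 9 in the basic medium that cyclises it.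

9 ⇒ 8 ⇒ 7. The O–CH2 bond of the oxirane is cut to a 1,2-diol. The oxirane is only the activated form of the diol, and its closure at the primary carbon leaves Cb untouched. The forward step needs sulfonylation of the primary hydroxyl only.

7 ⇒ 4 + 6. The Ca–O3' bond is cut. This is the convergent union of the two aryl halves, and it places O3' on the benzylic carbon, the natural site of attack on an aryl epoxy alcohol. The forward step must invert Ca cleanly, since Ca cannot be corrected later while the para oxygen is benzylated. Only the 3-hydroxyl of 6 may be free.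

6 ⇒ 5 and 4 ⇒ 3 ⇒ 2 ⇒ 1. One O–allyl bond is cut in 6, the oxirane oxygen is removed from 4, and the allylic alcohol 3 is traced through the ester 2 to the cinnamic acid 1. The forward steps need regioselective allylation of the more acidic 4-hydroxyl of 5, and face-selective epoxidation of an E allylic alcohol, which sets Cb and, after inversion, Ca.

## Other disconnections considered

Alternative 1: The cut runs through C4a–C4 and C8a–O1. Ring A is delivered as an aryne, and C2–C3–C4 arrives with ring B as the arylpropiolic acid A2 (finished dioxane; phenol and CH2OH as benzyl ethers). In the forward step CsF would release the aryne from the silyl triflate A3. The carboxylate oxygen of A2 adds to the aryne carbon remote from the flanking benzyloxy group, the aryl anion beside that group attacks the acyl carbon, and the four-membered intermediate opens to the ortho-hydroxyaryl ynone A1. A1 then needs a separate 6-endo-dig closure to form ring C.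
- In favour: two bonds of ring A form in one operation, the alkoxy group next to the aryne dictates the regiochemistry, and the medium is nearly neutral. No strong base or acid touches the benzylic ether at Ca, and on this point the alternative is better than the enolate and acid steps of the chosen plan.
- Against: it does nothing for the dioxane, whose stereocentres would still have to come from the epoxide opening. A2 lies about four steps beyond the ester stage (reduction, oxidation, alkyne homologation, carboxylation) and A3 about four steps from a phloroglucinol ether. Foreseeable leaks are O-arylation without acyl migration, decarboxylation of the propiolic acid and 5-exo closure to an aurone. The alkyl benzyl ether on CH2OH would need a longer hydrogenolysis next to the Ca–O3' bond.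
- Comparison: on structure the plans are equal in convergence, since both join ring A late to a chiral ring B block. On mechanism the aryne route is milder but has more competing channels. On step economy it is longer by about three to four steps.

Alternative 2: The cut takes C4 out as carbon monoxide and breaks C4a–C4, C4–C3 and O1–C2. This leaves the iodophenol A5 and the terminal alkyne A6, which already contains the dioxane. In the forward step zerovalent palladium formed from PdCl2(PPh3)2 would insert into the C–I bond of A5 and CO insertion would give an aroyl palladium species. Coupling with the acetylide of A6 in Et2NH gives the ynone, and 6-endo-dig attack of the phenol closes ring C to A4.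
- In favour: three bonds and one ring form in one flask, more bond formation per step than in the chosen plan. The conditions are mildly basic, without acid, and the silyl ether survives. On these points it is the better plan.
- Against: the C–I bond of A5 lies between two oxygen substituents on a very electron-rich ring, so oxidative addition should be slow. Coupling without CO uptake or 5-exo closure to an aurone can intervene, A5 needs a regioselective iodination, and CO must be handled under pressure. A6 costs three steps from 12 (reduction, oxidation, Seyferth–Gilbert homologation) and A4 still needs fluoride and hydrogenolysis. That is six steps from 12 against five in the chosen route (steps 9, 11, 12, 13, 14). It also leaves the stereochemical problem untouched.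
- Comparison: structurally it is the equal of the chosen plan in convergence. Mechanistically it replaces a predictable intramolecular acyl transfer by a three-component catalytic cycle with a hindered partner. In step count it is one to two steps longer.

Alternative 3: The cut is the aryl–oxygen bond C3'–O3' instead of the alkyl–oxygen bond Cb–O4'. The precursor is the threo bromo alcohol A8, in which Cb is already bonded to O4' and Ca carries a free benzylic hydroxyl. In the forward step palladium (Pd(OAc)2 with a di-tert-butylphosphinobiaryl ligand) would insert into the C3'–Br bond, Cs2CO3 would bring the Ca alkoxide onto the metal, and C–O reductive elimination would give A7. A7 is the same compound as 12.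
- In favour: neither stereocentre is touched in the ring closure, there is no exo versus endo question, and the position of bromine fixes the ring size. On the stereochemical security of the closing event it is the better plan, and it is the equal of the chosen plan in meeting the route at 12.
- Against: the difficulty moves into A8. Its Cb–O4' bond must be made intermolecularly by SN2 at secondary Cb with the doubly ortho-substituted phenol of the bromo ester A9. That is the same inversion at Cb as in the chosen plan, but without a tether. The parent triol needs its three hydroxyls differentiated. The palladium alkoxide of a secondary benzylic alcohol has a β-hydrogen, so oxidation to the aryl ketone with reduction of C–Br competes, on an ortho-alkoxy aryl bromide that adds slowly.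
- Comparison: structurally both plans build the same ring from the same two halves. Mechanistically the chosen plan closes the ring by an intramolecular SN2 with K2CO3 and needs palladium only to unmask the phenol, whereas A8 needs a metal–ligand system for the bond-forming event. In step count the alternative is about two steps longer.

Key step: step 7

Remark: Ca is the aryl-bearing dioxane carbon on O3' and Cb the CH2OH-bearing carbon on O4'. Commercial sinapic acid is taken as the pure E isomer. (R)-Ca/(S)-Cb in 10 and (R,R) in 11 differ by exactly one inversion at Cb, so both structures are used as drawn.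

## Route

Step 1
Reactants: 1 sinapic acid, (E)-3-(4-hydroxy-3,5-dimethoxyphenyl)prop-2-enoic acid
Product: 2 benzyl (E)-3-[4-(benzyloxy)-3,5-dimethoxyphenyl]prop-2-enoate
Conditions: BnBr (2.5 equiv), K2CO3, DMF, 60 °C
Reagents that add atoms: benzyl bromide, BrCc1ccccc1
Why: Double O-alkylation (Williamson ether synthesis at the phenoxide, SN2 esterification at the carboxylate) by a reactive benzylic bromide; the E double bond is not touched.

Step 2
Reactants: 2 benzyl (E)-3-[4-(benzyloxy)-3,5-dimethoxyphenyl]prop-2-enoate
Product: 3 (E)-3-[4-(benzyloxy)-3,5-dimethoxyphenyl]prop-2-en-1-ol (O-benzylsinapyl alcohol)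
Conditions: iBu2AlH (2.5 equiv), CH2Cl2, −78 → 0 °C; aq. potassium sodium tartrate (KNaC4H4O6)
Reagents that add atoms: none
Why: 1,2-Reduction of an α,β-unsaturated ester by an aluminium hydride at low temperature should give the allylic alcohol without conjugate reduction; the aryl benzyl ether is inert and the benzyl alcohol released is removed on chromatography.

Step 3
Reactants: 3 (E)-3-[4-(benzyloxy)-3,5-dimethoxyphenyl]prop-2-en-1-ol
Product: 4 [(2S,3S)-3-[4-(benzyloxy)-3,5-dimethoxyphenyl]oxiran-2-yl]methanol
Conditions: Ti(OiPr)4 (10 mol%), L-(+)-diisopropyl tartrate (12 mol%), t-BuOOH (2 equiv, isooctane), 4 Å MS, CH2Cl2, −20 °C; non-acidic work-up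
Reagents that add atoms: tert-butyl hydroperoxide, CC(C)(C)OO
Why: Sharpless asymmetric epoxidation: the titanium–L-(+)-tartrate complex binds the allylic alkoxide and the peroxide and delivers oxygen to the face of the E alkene that gives the (2S,3S)-epoxy alcohol. This sets Cb (S) and the provisional configuration of Ca; molecular sieves allow catalytic titanium and the non-acidic work-up protects the aryl oxirane.

Step 4
Reactants: 5 methyl 3,4-dihydroxy-5-methoxybenzoate
Product: 6 methyl 3-hydroxy-5-methoxy-4-(prop-2-enyloxy)benzoate
Conditions: allyl bromide (1.05 equiv), Li2CO3 (1.1 equiv), DMF, 45 °C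
Reagents that add atoms: allyl bromide, C=CCBr
Why: Williamson monoalkylation under a weak base: the 4-hydroxyl, para to the ester, is the more acidic phenol and is ionised preferentially, so allylation should occur there and leave the 3-hydroxyl free as the later nucleophile.

Step 5
Reactants: 4 [(2S,3S)-3-[4-(benzyloxy)-3,5-dimethoxyphenyl]oxiran-2-yl]methanol; 6 methyl 3-hydroxy-5-methoxy-4-(prop-2-enyloxy)benzoate
Product: 7 methyl 3-{[(1R,2S)-1-[4-(benzyloxy)-3,5-dimethoxyphenyl]-2,3-dihydroxypropyl]oxy}-5-methoxy-4-(prop-2-enyloxy)benzoate (erythro diol)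
Conditions: Ti(OiPr)4 (1.5 equiv), 6 (2 equiv), CH2Cl2, rt; aq. tartaric acid work-up
Reagents that add atoms: none
Why: Titanium-mediated regioselective opening of a 2,3-epoxy alcohol: the substrate binds tetravalent titanium through its alkoxide and oxirane oxygen, which activates C3, here also the benzylic carbon Ca, toward the titanium-bound aryloxide of 6. Backside attack inverts Ca (S to R) and leaves Cb (S) untouched, so the erythro ether with O3' on Ca should result.

Step 6
Reactants: 7 methyl 3-{[(1R,2S)-1-[4-(benzyloxy)-3,5-dimethoxyphenyl]-2,3-dihydroxypropyl]oxy}-5-methoxy-4-(prop-2-enyloxy)benzoate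
Product: 9 methyl 3-{(R)-[4-(benzyloxy)-3,5-dimethoxyphenyl][(2S)-oxiran-2-yl]methoxy}-5-methoxy-4-(prop-2-enyloxy)benzoate, via primary tosylate 8 (not isolated)
Conditions: TsCl (1.1 equiv), Et3N, Bu2SnO (2 mol%), CH2Cl2, 0 °C → rt; then K2CO3, MeOH, rt
Reagents that add atoms: none
Why: Tin-catalysed sulfonylation of a 1,2-diol is selective for the primary hydroxyl; K2CO3 in methanol then lets the Cb alkoxide displace the tosylate (intramolecular Williamson closure, 3-exo-tet). Substitution occurs at CH2, so Cb (S) and Ca (R) keep their configurations.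

Step 7
Reactants: 9 methyl 3-{(R)-[4-(benzyloxy)-3,5-dimethoxyphenyl][(2S)-oxiran-2-yl]methoxy}-5-methoxy-4-(prop-2-enyloxy)benzoate
Product: 11 methyl (2R,3R)-2-[4-(benzyloxy)-3,5-dimethoxyphenyl]-3-(hydroxymethyl)-5-methoxy-2,3-dihydro-1,4-benzodioxine-7-carboxylate, via epoxy phenol 10 (not isolated)
Conditions: Pd(PPh3)4 (3 mol%), K2CO3 (3 equiv), MeOH–THF, rt → 45 °C
Reagents that add atoms: none
Why: Zerovalent palladium ionises the aryl allyl ether of 9 (Tsuji–Trost type cleavage, the para-ester phenoxide being a good leaving group) and methoxide takes up the allyl group, so the potassium phenoxide of 10 forms in the basic medium and is never stored. Its O4' then attacks the oxirane carbon Cb from the side opposite the Cb–O bond in an SN2 reaction, which forms Cb–O4' and releases the oxirane oxygen as the primary alkoxide, protonated at once by methanol. The closest known reaction type is the base-mediated cyclisation of 2-(oxiranylmethoxy)phenols to 2-hydroxymethyl-1,4-benzodioxanes, the second stage of the catechol–epichlorohydrin reaction. The dioxane ring closes in the 6-exo-tet mode; the competing 7-endo attack at the CH2 terminus would give a 1,5-benzodioxepin-3-ol. The one new stereocentre, Cb, is controlled by the substrate: its (S) configuration from the Sharpless epoxidation is converted stereospecifically into (R) by inversion while Ca (R) is a spectator, so the trans-(2R,3R) ring with both substituents equatorial should result. The step needs exo regioselectivity and clean inversion; the five-atom tether O4'–C4'–C3'–O3'–Ca brings the phenoxide in line with the Cb–O bond but not with the CH2–O bond, and a concerted opening at a non-benzylic carbon leaves no path to retention. It also needs chemoselectivity over methanolysis of the oxirane and over ester exchange, which the high effective molarity of the internal phenoxide and the mild temperature should secure.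

Step 8
Reactants: 11 methyl (2R,3R)-2-[4-(benzyloxy)-3,5-dimethoxyphenyl]-3-(hydroxymethyl)-5-methoxy-2,3-dihydro-1,4-benzodioxine-7-carboxylate
Product: 12 methyl (2R,3R)-2-[4-(benzyloxy)-3,5-dimethoxyphenyl]-3-{[(tert-butyldimethylsilyl)oxy]methyl}-5-methoxy-2,3-dihydro-1,4-benzodioxine-7-carboxylate
Conditions: TBSCl (1.3 equiv), imidazole, DMF, rt
Reagents that add atoms: tert-butyldimethylsilyl chloride, CC(C)(C)[Si](C)(C)Cl
Why: Imidazole-promoted silylation of a primary alcohol; it blocks the only other nucleophile before the carboxyl group is activated.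

Step 9
Reactants: 12 methyl (2R,3R)-2-[4-(benzyloxy)-3,5-dimethoxyphenyl]-3-{[(tert-butyldimethylsilyl)oxy]methyl}-5-methoxy-2,3-dihydro-1,4-benzodioxine-7-carboxylate
Product: 13 (2R,3R)-2-[4-(benzyloxy)-3,5-dimethoxyphenyl]-3-{[(tert-butyldimethylsilyl)oxy]methyl}-5-methoxy-2,3-dihydro-1,4-benzodioxine-7-carboxylic acid
Conditions: LiOH·H2O (5 equiv), THF–MeOH–H2O, 40 °C; then 1 M HCl to pH 4, 0 °C
Reagents that add atoms: lithium hydroxide, [Li+].[OH-]
Why: Saponification of the methyl ester by acyl–oxygen cleavage; the primary silyl ether, the benzyl ether and the dioxane are stable to aqueous LiOH and neither stereocentre is acidic.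

Step 10
Reactants: 14 2,4,6-trihydroxyacetophenone
Product: 15 1-[2,4-bis(benzyloxy)-6-hydroxyphenyl]ethanone
Conditions: BnBr (2.1 equiv), K2CO3 (2.2 equiv), DMF, rt
Reagents that add atoms: benzyl bromide, BrCc1ccccc1
Why: Williamson benzylation; the hydroxyl para to the acetyl group and one ortho hydroxyl react, while the remaining ortho hydroxyl is held in a hydrogen bond to the ketone and should stay free with two equivalents of halide.

Step 11
Reactants: 13 (2R,3R)-2-[4-(benzyloxy)-3,5-dimethoxyphenyl]-3-{[(tert-butyldimethylsilyl)oxy]methyl}-5-methoxy-2,3-dihydro-1,4-benzodioxine-7-carboxylic acid; 15 1-[2,4-bis(benzyloxy)-6-hydroxyphenyl]ethanone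
Product: 16 2-acetyl-3,5-bis(benzyloxy)phenyl (2R,3R)-2-[4-(benzyloxy)-3,5-dimethoxyphenyl]-3-{[(tert-butyldimethylsilyl)oxy]methyl}-5-methoxy-2,3-dihydro-1,4-benzodioxine-7-carboxylate
Conditions: EDC·HCl (1.5 equiv), DMAP (0.5 equiv), CH2Cl2, rt
Reagents that add atoms: none
Why: Steglich esterification (carbodiimide activation, acyl transfer through the acylpyridinium ion) between the only free phenol of 15 and the only carboxyl group of 13.

Step 12
Reactants: 16 2-acetyl-3,5-bis(benzyloxy)phenyl (2R,3R)-2-[4-(benzyloxy)-3,5-dimethoxyphenyl]-3-{[(tert-butyldimethylsilyl)oxy]methyl}-5-methoxy-2,3-dihydro-1,4-benzodioxine-7-carboxylate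
Product: 17 1-[2,4-bis(benzyloxy)-6-hydroxyphenyl]-3-[(2R,3R)-2-[4-(benzyloxy)-3,5-dimethoxyphenyl]-3-{[(tert-butyldimethylsilyl)oxy]methyl}-5-methoxy-2,3-dihydro-1,4-benzodioxin-7-yl]propane-1,3-dione
Conditions: LiN(SiMe3)2 (3 equiv), THF, −78 °C → rt; AcOH quench
Reagents that add atoms: none
Why: Baker–Venkataraman rearrangement: the lithium enolate of the acetyl group attacks the neighbouring aryl ester carbonyl through a six-membered cyclic alkoxide, whose collapse moves the acyl group from oxygen to carbon (C2–C3 bond), driven by formation of the phenoxide and the diketone enolate. The non-nucleophilic amide base avoids ester cleavage.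

Step 13
Reactants: 17 1-[2,4-bis(benzyloxy)-6-hydroxyphenyl]-3-[(2R,3R)-2-[4-(benzyloxy)-3,5-dimethoxyphenyl]-3-{[(tert-butyldimethylsilyl)oxy]methyl}-5-methoxy-2,3-dihydro-1,4-benzodioxin-7-yl]propane-1,3-dione
Product: 19 5,7-bis(benzyloxy)-2-[(2R,3R)-2-[4-(benzyloxy)-3,5-dimethoxyphenyl]-3-(hydroxymethyl)-5-methoxy-2,3-dihydro-1,4-benzodioxin-7-yl]-4H-chromen-4-one, via hydroxy diketone 18 (not isolated)
Conditions: HCl (1.25 M in MeOH), 1,4-dioxane, rt; then 60 °C
Reagents that add atoms: none
Why: Acidic methanol removes the primary silyl ether at room temperature; on warming, the chelated phenol adds to the protonated carbonyl next to ring B and the 2-hydroxychromanone loses water to the chromone (acid-catalysed cyclodehydration of an ortho-hydroxydibenzoylmethane). A Brønsted acid of this strength should leave the aryl benzyl ethers and the dioxane intact.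

Step 14
Reactants: 19 5,7-bis(benzyloxy)-2-[(2R,3R)-2-[4-(benzyloxy)-3,5-dimethoxyphenyl]-3-(hydroxymethyl)-5-methoxy-2,3-dihydro-1,4-benzodioxin-7-yl]-4H-chromen-4-one
Product: 20 palstatin, 5,7-dihydroxy-2-[(2R,3R)-3-(hydroxymethyl)-2-(4-hydroxy-3,5-dimethoxyphenyl)-5-methoxy-2,3-dihydro-1,4-benzodioxin-7-yl]-4H-chromen-4-one
Conditions: H2 (1 atm), 10% Pd/C, THF–MeOH, rt
Reagents that add atoms: none
Why: Catalytic hydrogenolysis of three aryl benzyl ethers; these primary benzylic C–O bonds should be cleaved much faster than the secondary, ring-bound Ca–O3' bond. The conjugated C2=C3 bond of a flavone is slow to hydrogenate at one atmosphere, so the reaction is stopped after three equivalents of hydrogen.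

## Compound list

1 | sinapic acid, (E)-3-(4-hydroxy-3,5-dimethoxyphenyl)prop-2-enoic acid | COc1cc(/C=C/C(=O)O)cc(OC)c1O | starting material
2 | benzyl (E)-3-[4-(benzyloxy)-3,5-dimethoxyphenyl]prop-2-enoate | COc1cc(/C=C/C(=O)OCc2ccccc2)cc(OC)c1OCc1ccccc1 | intermediate
3 | (E)-3-[4-(benzyloxy)-3,5-dimethoxyphenyl]prop-2-en-1-ol | COc1cc(/C=C/CO)cc(OC)c1OCc1ccccc1 | intermediate
4 | [(2S,3S)-3-[4-(benzyloxy)-3,5-dimethoxyphenyl]oxiran-2-yl]methanol | OC[C@@H]1O[C@H]1c1cc(OC)c(OCc2ccccc2)c(OC)c1 | intermediate
5 | methyl 3,4-dihydroxy-5-methoxybenzoate | COC(=O)c1cc(O)c(O)c(OC)c1 | starting material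
6 | methyl 3-hydroxy-5-methoxy-4-(prop-2-enyloxy)benzoate | COC(=O)c1cc(O)c(OCC=C)c(OC)c1 | intermediate
7 | methyl 3-{[(1R,2S)-1-[4-(benzyloxy)-3,5-dimethoxyphenyl]-2,3-dihydroxypropyl]oxy}-5-methoxy-4-(prop-2-enyloxy)benzoate | COc1cc([C@@H](Oc2cc(C(=O)OC)cc(OC)c2OCC=C)[C@@H](O)CO)cc(OC)c1OCc1ccccc1 | intermediate
8 | methyl 3-{[(1R,2S)-1-[4-(benzyloxy)-3,5-dimethoxyphenyl]-2-hydroxy-3-[(4-methylbenzenesulfonyl)oxy]propyl]oxy}-5-methoxy-4-(prop-2-enyloxy)benzoate | COc1cc([C@@H](Oc2cc(C(=O)OC)cc(OC)c2OCC=C)[C@@H](O)COS(=O)(=O)c2ccc(C)cc2)cc(OC)c1OCc1ccccc1 | intermediate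
9 | methyl 3-{(R)-[4-(benzyloxy)-3,5-dimethoxyphenyl][(2S)-oxiran-2-yl]methoxy}-5-methoxy-4-(prop-2-enyloxy)benzoate | COc1cc([C@@H](Oc2cc(C(=O)OC)cc(OC)c2OCC=C)[C@@H]4CO4)cc(OC)c1OCc1ccccc1 | intermediate
10 | methyl 3-{(R)-[4-(benzyloxy)-3,5-dimethoxyphenyl][(2S)-oxiran-2-yl]methoxy}-4-hydroxy-5-methoxybenzoate | COc1cc([C@@H](Oc2cc(C(=O)OC)cc(OC)c2O)[C@@H]4CO4)cc(OC)c1OCc1ccccc1 | intermediate
11 | methyl (2R,3R)-2-[4-(benzyloxy)-3,5-dimethoxyphenyl]-3-(hydroxymethyl)-5-methoxy-2,3-dihydro-1,4-benzodioxine-7-carboxylate | COc1cc([C@H]2Oc3cc(C(=O)OC)cc(OC)c3O[C@@H]2CO)cc(OC)c1OCc1ccccc1 | intermediate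
12 | methyl (2R,3R)-2-[4-(benzyloxy)-3,5-dimethoxyphenyl]-3-{[(tert-butyldimethylsilyl)oxy]methyl}-5-methoxy-2,3-dihydro-1,4-benzodioxine-7-carboxylate | COc1cc([C@H]2Oc3cc(C(=O)OC)cc(OC)c3O[C@@H]2CO[Si](C)(C)C(C)(C)C)cc(OC)c1OCc1ccccc1 | intermediate
13 | (2R,3R)-2-[4-(benzyloxy)-3,5-dimethoxyphenyl]-3-{[(tert-butyldimethylsilyl)oxy]methyl}-5-methoxy-2,3-dihydro-1,4-benzodioxine-7-carboxylic acid | COc1cc([C@H]2Oc3cc(C(=O)O)cc(OC)c3O[C@@H]2CO[Si](C)(C)C(C)(C)C)cc(OC)c1OCc1ccccc1 | intermediate
14 | 2,4,6-trihydroxyacetophenone | CC(=O)c1c(O)cc(O)cc1O | starting material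
15 | 1-[2,4-bis(benzyloxy)-6-hydroxyphenyl]ethanone | CC(=O)c1c(O)cc(OCc2ccccc2)cc1OCc1ccccc1 | intermediate
16 | 2-acetyl-3,5-bis(benzyloxy)phenyl (2R,3R)-2-[4-(benzyloxy)-3,5-dimethoxyphenyl]-3-{[(tert-butyldimethylsilyl)oxy]methyl}-5-methoxy-2,3-dihydro-1,4-benzodioxine-7-carboxylate | COc1cc([C@H]2Oc3cc(C(=O)Oc4cc(OCc5ccccc5)cc(OCc5ccccc5)c4C(C)=O)cc(OC)c3O[C@@H]2CO[Si](C)(C)C(C)(C)C)cc(OC)c1OCc1ccccc1 | intermediate
17 | 1-[2,4-bis(benzyloxy)-6-hydroxyphenyl]-3-[(2R,3R)-2-[4-(benzyloxy)-3,5-dimethoxyphenyl]-3-{[(tert-butyldimethylsilyl)oxy]methyl}-5-methoxy-2,3-dihydro-1,4-benzodioxin-7-yl]propane-1,3-dione | COc1cc([C@H]2Oc3cc(C(=O)CC(=O)c4c(O)cc(OCc5ccccc5)cc4OCc4ccccc4)cc(OC)c3O[C@@H]2CO[Si](C)(C)C(C)(C)C)cc(OC)c1OCc1ccccc1 | intermediate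
18 | 1-[2,4-bis(benzyloxy)-6-hydroxyphenyl]-3-[(2R,3R)-2-[4-(benzyloxy)-3,5-dimethoxyphenyl]-3-(hydroxymethyl)-5-methoxy-2,3-dihydro-1,4-benzodioxin-7-yl]propane-1,3-dione | COc1cc([C@H]2Oc3cc(C(=O)CC(=O)c4c(O)cc(OCc5ccccc5)cc4OCc4ccccc4)cc(OC)c3O[C@@H]2CO)cc(OC)c1OCc1ccccc1 | intermediate
19 | 5,7-bis(benzyloxy)-2-[(2R,3R)-2-[4-(benzyloxy)-3,5-dimethoxyphenyl]-3-(hydroxymethyl)-5-methoxy-2,3-dihydro-1,4-benzodioxin-7-yl]-4H-chromen-4-one | COc1cc([C@H]2Oc3cc(-c4cc(=O)c5c(OCc6ccccc6)cc(OCc6ccccc6)cc5o4)cc(OC)c3O[C@@H]2CO)cc(OC)c1OCc1ccccc1 | intermediate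
20 | palstatin, 5,7-dihydroxy-2-[(2R,3R)-3-(hydroxymethyl)-2-(4-hydroxy-3,5-dimethoxyphenyl)-5-methoxy-2,3-dihydro-1,4-benzodioxin-7-yl]-4H-chromen-4-one | COc1cc([C@H]2Oc3cc(-c4cc(=O)c5c(O)cc(O)cc5o4)cc(OC)c3O[C@@H]2CO)cc(OC)c1O | target

## Step count and least certain steps

Total step count: 14 (steps 4 and 10 are one-step side branches). Longest linear sequence: 12 steps, from 1 through steps 1, 2, 3, 5, 6, 7, 8, 9, 11, 12, 13 and 14.

**Step 7 (key step).**
- What may go wrong: opening of the oxirane at the CH2 terminus in the 7-endo mode, intermolecular methanolysis of the oxirane before the phenoxide is released, or slow substitution at Cb. Cb is flanked by the branched carbon Ca, and the phenoxide is weakened by the para ester.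
- Fallback: from 7, the primary hydroxyl would be silylated selectively (TBSCl, imidazole, CH2Cl2, 0 °C) to the mono-silyl ether F1. The allyl group would be removed (Pd(PPh3)4, K2CO3, MeOH) to give the phenol F2. An intramolecular Mitsunobu reaction (PPh3, diisopropyl azodicarboxylate, THF, 0 °C → rt) would then let O4' displace the activated Cb hydroxyl with inversion. No electrophilic CH2 is present, so a seven-membered ring cannot form. The sequence returns to the route at 12 in the same number of operations.

**Step 5.**
- What may go wrong: partial ionisation at the benzylic carbon, with loss of configurational integrity at Ca, which cannot be repaired later while the para oxygen is benzylated. Isopropoxide may compete as the nucleophile, and ester exchange at the methyl ester may occur on the titanium centre.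
- Fallback: from 4, the hydroxyl would be capped (tert-butyldiphenylsilyl chloride, imidazole, CH2Cl2) to give the epoxy silyl ether F3. F3 would be opened by the caesium phenoxide of 6 (Cs2CO3, DMF, 70 °C) in a purely SN2 process at the benzylic carbon, giving the hydroxy silyl ether F4. The position next to the CH2O group is deactivated and no Payne rearrangement is possible. Bu4NF in THF would then give 7, where the route is rejoined.

**Step 3.**
- What may go wrong: opening of the electron-rich aryl oxirane by isopropanol or tartrate on the Lewis acidic titanium centre, or decomposition of 4 during work-up and isolation.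
- Fallback: from 3, a Shi epoxidation with the enantiomer of the fructose-derived ketone catalyst (KHSO5 as the triple salt 2KHSO5·KHSO4·K2SO4, K2CO3 buffer, MeCN–dimethoxymethane–water, 0 °C) would deliver 4 directly under basic, metal-free conditions. It returns to the route at 4 and makes no new compound.

**Step 13.**
- What may go wrong: acid-promoted ionisation of the Ca–O3' bond with capture by methanol or epimerisation, or stalling at the 2-hydroxychromanone or a methyl ketal. Loss of the peri benzyl ether would be harmless because step 14 removes it anyway.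
- Fallback: from 17, ring closure and deprotection would be separated. TsOH·H2O (cat.) in toluene at 80 °C over 4 Å MS, an aprotic medium without a nucleophile for a benzylic cation, would give the silyl flavone F5. Buffered Bu4NF (AcOH, THF, 0 °C) would then give 19, where the route is rejoined.

## Further compounds

F1 | step 7 | methyl 3-{[(1R,2S)-1-[4-(benzyloxy)-3,5-dimethoxyphenyl]-3-[(tert-butyldimethylsilyl)oxy]-2-hydroxypropyl]oxy}-5-methoxy-4-(prop-2-enyloxy)benzoate | COc1cc([C@@H](Oc2cc(C(=O)OC)cc(OC)c2OCC=C)[C@@H](O)CO[Si](C)(C)C(C)(C)C)cc(OC)c1OCc1ccccc1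
F2 | step 7 | methyl 3-{[(1R,2S)-1-[4-(benzyloxy)-3,5-dimethoxyphenyl]-3-[(tert-butyldimethylsilyl)oxy]-2-hydroxypropyl]oxy}-4-hydroxy-5-methoxybenzoate | COc1cc([C@@H](Oc2cc(C(=O)OC)cc(OC)c2O)[C@@H](O)CO[Si](C)(C)C(C)(C)C)cc(OC)c1OCc1ccccc1
F3 | step 5 | tert-butyl{[(2S,3S)-3-[4-(benzyloxy)-3,5-dimethoxyphenyl]oxiran-2-yl]methoxy}diphenylsilane | CC(C)(C)[Si](OC[C@@H]1O[C@H]1c1cc(OC)c(OCc2ccccc2)c(OC)c1)(c1ccccc1)c1ccccc1
F4 | step 5 | methyl 3-{[(1R,2S)-1-[4-(benzyloxy)-3,5-dimethoxyphenyl]-3-[(tert-butyldiphenylsilyl)oxy]-2-hydroxypropyl]oxy}-5-methoxy-4-(prop-2-enyloxy)benzoate | COc1cc([C@@H](Oc2cc(C(=O)OC)cc(OC)c2OCC=C)[C@@H](O)CO[Si](c2ccccc2)(c2ccccc2)C(C)(C)C)cc(OC)c1OCc1ccccc1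
F0 | step 3 | none | none
F5 | step 13 | 5,7-bis(benzyloxy)-2-[(2R,3R)-2-[4-(benzyloxy)-3,5-dimethoxyphenyl]-3-{[(tert-butyldimethylsilyl)oxy]methyl}-5-methoxy-2,3-dihydro-1,4-benzodioxin-7-yl]-4H-chromen-4-one | COc1cc([C@H]2Oc3cc(-c4cc(=O)c5c(OCc6ccccc6)cc(OCc6ccccc6)cc5o4)cc(OC)c3O[C@@H]2CO[Si](C)(C)C(C)(C)C)cc(OC)c1OCc1ccccc1
A1 | alternative 1 | 1-[2,4-bis(benzyloxy)-6-hydroxyphenyl]-3-[(2R,3R)-2-[4-(benzyloxy)-3,5-dimethoxyphenyl]-3-[(benzyloxy)methyl]-5-methoxy-2,3-dihydro-1,4-benzodioxin-7-yl]prop-2-yn-1-one | COc1cc([C@H]2Oc3cc(C#CC(=O)c4c(O)cc(OCc5ccccc5)cc4OCc4ccccc4)cc(OC)c3O[C@@H]2COCc4ccccc4)cc(OC)c1OCc1ccccc1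
A2 | alternative 1 | 3-[(2R,3R)-2-[4-(benzyloxy)-3,5-dimethoxyphenyl]-3-[(benzyloxy)methyl]-5-methoxy-2,3-dihydro-1,4-benzodioxin-7-yl]prop-2-ynoic acid | COc1cc([C@H]2Oc3cc(C#CC(=O)O)cc(OC)c3O[C@@H]2COCc4ccccc4)cc(OC)c1OCc1ccccc1
A3 | alternative 1 | 3,5-bis(benzyloxy)-2-(trimethylsilyl)phenyl trifluoromethanesulfonate | C[Si](C)(C)c1c(OCc2ccccc2)cc(OCc2ccccc2)cc1OS(=O)(=O)C(F)(F)F
A4 | alternative 2 | 5,7-bis(benzyloxy)-2-[(2R,3R)-2-[4-(benzyloxy)-3,5-dimethoxyphenyl]-3-{[(tert-butyldimethylsilyl)oxy]methyl}-5-methoxy-2,3-dihydro-1,4-benzodioxin-7-yl]-4H-chromen-4-one | COc1cc([C@H]2Oc3cc(-c4cc(=O)c5c(OCc6ccccc6)cc(OCc6ccccc6)cc5o4)cc(OC)c3O[C@@H]2CO[Si](C)(C)C(C)(C)C)cc(OC)c1OCc1ccccc1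
A5 | alternative 2 | 3,5-bis(benzyloxy)-2-iodophenol | Oc1cc(OCc2ccccc2)cc(OCc2ccccc2)c1I
A6 | alternative 2 | (2R,3R)-2-[4-(benzyloxy)-3,5-dimethoxyphenyl]-3-{[(tert-butyldimethylsilyl)oxy]methyl}-7-ethynyl-5-methoxy-2,3-dihydro-1,4-benzodioxine | COc1cc([C@H]2Oc3cc(C#C)cc(OC)c3O[C@@H]2CO[Si](C)(C)C(C)(C)C)cc(OC)c1OCc1ccccc1
A7 | alternative 3 | methyl (2R,3R)-2-[4-(benzyloxy)-3,5-dimethoxyphenyl]-3-{[(tert-butyldimethylsilyl)oxy]methyl}-5-methoxy-2,3-dihydro-1,4-benzodioxine-7-carboxylate | COc1cc([C@H]2Oc3cc(C(=O)OC)cc(OC)c3O[C@@H]2CO[Si](C)(C)C(C)(C)C)cc(OC)c1OCc1ccccc1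
A8 | alternative 3 | methyl 4-{[(1R,2R)-1-[4-(benzyloxy)-3,5-dimethoxyphenyl]-3-[(tert-butyldimethylsilyl)oxy]-1-hydroxypropan-2-yl]oxy}-3-bromo-5-methoxybenzoate | COc1cc([C@@H](O)[C@@H](CO[Si](C)(C)C(C)(C)C)Oc2c(Br)cc(C(=O)OC)cc2OC)cc(OC)c1OCc1ccccc1
A9 | alternative 3 | methyl 3-bromo-4-hydroxy-5-methoxybenzoate | COC(=O)c1cc(Br)c(O)c(OC)c1
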